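**Plan**

1. Numbering: butenolide O1, C2(=O), C3(Me), C4(H), C5; side chain C1'–C9' outward from C5. Cuts, in order: C5=C1' (back to C5–H/C1'–OH); then both ring C–C bonds C4–C5 and C2–C3 together; then oxazole C2–C1' (isocyanide α-addition to an aldehyde); then C3'–C4' (Negishi), C4'=C5' (Takai), C6'=C7' (Wittig), furan–C9' (Negishi) and furan–CH2–furan.
2. Enabling feature: lactone O1 lies between C5 and C2 just as the ring oxygen of an oxazole lies between its C2 and C5, and C3(Me)=C4(H) is a propyne unit. A 5-aminooxazole therefore serves as a temporary ring that offers C5–O1–C2 as a diene; the alkyne closes the butenolide at both C–C bonds and oxazole N3–C4 leaves as acetonitrile.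
3. Helpers: the C1' oxygen (needed anyway for the alkene) carries an i-Pr2Si tether that decides which alkyne carbon meets which oxazole carbon. Morpholine (hydrolysis), silicon (fluoride) and the C1' oxygen (elimination) are removed after the ring is made.
4. Forward order: furylmethylfuran 5 → aldehyde 8 → E-enal 10 → E,E-dienyl iodide 11 → chiral ester 13 → aldehyde 14 → oxazole 18 → tethered oxazole 22 → butenolide ring 25 → C5 equilibration 26 → desilylation 27 → exocyclic alkene 29.
5. Stereochemistry: C2' (S) is bought with zinc reagent 12; 4'E and 6'E come from the Takai and Wittig olefinations; 5E comes from the erythro C5/C1' pair, set thermodynamically inside the tethered bicycle (step 14), followed by stereospecific anti-elimination (step 16).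

Key step: step 13

Remark: the carbinol carbon C1' made in step 10 arises as both epimers and is erased in step 16; the C5 centre set in step 14 follows it (erythro in each series), so both series should give 29; names and SMILES show the (1'S) series.

**Route**

Step 1
Reactants: 1 3-bromofuran; 2 4-bromofuran-2-carbaldehyde
Product: 4 (4-bromofuran-2-yl)(furan-3-yl)methanol, via furan-3-yllithium 3 (not isolated)
Conditions: n-BuLi, THF, −78 °C; then 2, −78 °C; H2O
Reagents that add atoms: none
Why: Bromine–lithium exchange on 1 gives 3 at −78 °C, which should add to the formyl group of 2 faster than it exchanges with the ring bromide (organolithium 1,2-addition); the racemic carbinol centre is removed in step 2.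

Step 2
Reactants: 4 (4-bromofuran-2-yl)(furan-3-yl)methanol
Product: 5 4-bromo-2-(furan-3-ylmethyl)furan
Conditions: Et3SiH, CF3CO2H, CH2Cl2, 0 °C
Reagents that add atoms: none
Why: The carbinol flanked by two furans ionises readily and the cation is trapped by hydride from the silane (ionic hydrogenation), the ring bromide being untouched.

Step 3
Reactants: 5 4-bromo-2-(furan-3-ylmethyl)furan; 6 (3-ethoxy-3-oxopropyl)zinc bromide
Product: 7 ethyl 3-[5-(furan-3-ylmethyl)furan-3-yl]propanoate
Conditions: Pd(OAc)2 (cat.), SPhos, THF, 50 °C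
Reagents that add atoms: none
Why: Negishi sp2–sp3 coupling of a heteroaryl bromide with a primary, ester-bearing alkylzinc halide, which tolerates the ester and both furans.

Step 4
Reactants: 7 ethyl 3-[5-(furan-3-ylmethyl)furan-3-yl]propanoate
Product: 8 3-[5-(furan-3-ylmethyl)furan-3-yl]propanal
Conditions: i-Bu2AlH, CH2Cl2, −78 °C; Rochelle salt work-up
Reagents that add atoms: none
Why: At −78 °C the aluminium hemiacetal formed by one hydride transfer survives until work-up, so the ester stops at the aldehyde (partial i-Bu2AlH reduction).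

Step 5
Reactants: 8 3-[5-(furan-3-ylmethyl)furan-3-yl]propanal; 9 2-(triphenyl-λ5-phosphanylidene)propanal
Product: 10 (2E)-5-[5-(furan-3-ylmethyl)furan-3-yl]-2-methylpent-2-enal
Conditions: toluene, 80 °C
Reagents that add atoms: none
Why: Wittig olefination with a formyl-stabilised ylide, which reacts once with the more electrophilic saturated aldehyde and should give the (E)-trisubstituted enal.

Step 6
Reactants: 10 (2E)-5-[5-(furan-3-ylmethyl)furan-3-yl]-2-methylpent-2-enal
Product: 11 2-(furan-3-ylmethyl)-4-[(3E,5E)-6-iodo-4-methylhexa-3,5-dien-1-yl]furan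
Conditions: CrCl2, CHI3, THF, 0 °C → rt
Reagents that add atoms: iodoform, IC(I)I
Why: Takai iodo-olefination: the geminal dichromium species from CHI3 and CrCl2 adds to the aldehyde and eliminates to the (E)-iodoalkene, leaving the existing (E)-double bond unchanged.

Step 7
Reactants: 11 2-(furan-3-ylmethyl)-4-[(3E,5E)-6-iodo-4-methylhexa-3,5-dien-1-yl]furan; 12 [(2R)-3-methoxy-2-methyl-3-oxopropyl]zinc bromide
Product: 13 methyl (2S,4E,6E)-9-[5-(furan-3-ylmethyl)furan-3-yl]-2,6-dimethylnona-4,6-dienoate
Conditions: Pd(PPh3)4 (cat.), THF, rt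
Reagents that add atoms: none
Why: Negishi coupling of an alkenyl iodide with a primary alkylzinc bromide keeps the diene geometry, and the stereocentre next to the zinc-bearing carbon is not involved, so C2' (S) is taken unchanged from commercial 12.

Step 8
Reactants: 13 methyl (2S,4E,6E)-9-[5-(furan-3-ylmethyl)furan-3-yl]-2,6-dimethylnona-4,6-dienoate
Product: 14 (2S,4E,6E)-9-[5-(furan-3-ylmethyl)furan-3-yl]-2,6-dimethylnona-4,6-dienal
Conditions: i-Bu2AlH, CH2Cl2, −78 °C; Rochelle salt work-up; used at once
Reagents that add atoms: none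
Why: Partial i-Bu2AlH reduction via the stable aluminium hemiacetal; the cold, non-basic conditions should spare the α-stereocentre.

Step 9
Reactants: 15 ethyl 2-isocyanopropanoate; 16 morpholine
Product: 17 2-isocyano-1-(morpholin-4-yl)propan-1-one
Conditions: neat morpholine, rt
Reagents that add atoms: none
Why: Aminolysis of an ester activated by the α-isocyano group (acyl substitution); the isocyanide is inert to amines without acid or metal.

Step 10
Reactants: 14 (2S,4E,6E)-9-[5-(furan-3-ylmethyl)furan-3-yl]-2,6-dimethylnona-4,6-dienal; 17 2-isocyano-1-(morpholin-4-yl)propan-1-one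
Product: 18 (1S,2S,4E,6E)-9-[5-(furan-3-ylmethyl)furan-3-yl]-2,6-dimethyl-1-[4-methyl-5-(morpholin-4-yl)-1,3-oxazol-2-yl]nona-4,6-dien-1-ol (with its 1-epimer)
Conditions: LiBr, toluene, 60 °C
Reagents that add atoms: none
Why: Passerini-type α-addition: the isocyanide carbon attacks the LiBr-activated aldehyde, the amide oxygen closes onto the nitrilium ion and tautomerisation gives the aromatic 5-aminooxazole (the known oxazole synthesis from α-isocyanoacetamides and aldehydes); C1' forms as both epimers, which is harmless (see remark), and the neutral conditions should spare C2'.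

Step 11
Reactants: 19 dichlorodi(propan-2-yl)silane; 20 prop-1-yn-1-ylmagnesium bromide
Product: 21 chlorodi(propan-2-yl)(prop-1-yn-1-yl)silane
Conditions: excess 19, THF, −78 °C → rt; distillation
Reagents that add atoms: none
Why: Substitution at silicon by the alkynyl Grignard reagent; with excess dichlorosilane and two isopropyl groups the second substitution is slow, so the monochloride can be isolated.

Step 12
Reactants: 18 oxazole carbinol; 21 chlorodi(propan-2-yl)(prop-1-yn-1-yl)silane
Product: 22 4-{2-[(1S,2S,4E,6E)-1-{[di(propan-2-yl)(prop-1-yn-1-yl)silyl]oxy}-9-[5-(furan-3-ylmethyl)furan-3-yl]-2,6-dimethylnona-4,6-dien-1-yl]-4-methyl-1,3-oxazol-5-yl}morpholine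
Conditions: imidazole, DMAP (cat.), CH2Cl2, 0 °C → rt
Reagents that add atoms: none
Why: Silyl ether formation from a secondary alcohol and a chlorosilane; the isopropyl groups should make the alkoxy(alkynyl)silane stable enough to handle, and the weakly basic ring nitrogens do not interfere.

Step 13
Reactants: 22 silicon-tethered oxazole
Product: 25 silicon-tethered butenolide as a mixture of C5 epimers, via oxa-bridged cycloadduct 23 (not isolated), via aminofuran 24 (not isolated)
Conditions: 1,2-dichlorobenzene (0.01 M, degassed), 160 °C, sealed tube; cool; then THF–H2O–AcOH, 0 °C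
Reagents that add atoms: water, O
Why: Proposed new method: the 5-morpholino-oxazole of 22 is an electron-rich 2-azadiene whose termini C2 and C5 flank the ring oxygen, and the silicon-bound propynyl group should add across them in an intramolecular [4+2] cycloaddition to give 23, which loses acetonitrile (the old N3–C4 unit) by retro-[4+2] to the 2-aminofuran 24; mild aqueous acid then hydrolyses this cyclic ketene N,O-acetal to the lactone. The closest known reaction type is the intramolecular oxazole–alkyne Diels–Alder/retro-Diels–Alder synthesis of furans and butenolides through all-carbon or nitrogen-containing tethers, together with silicon-tethered intramolecular Diels–Alder reactions of alkynylsilanes; the Si–O tether on an oxazole is the untested element. The butenolide ring is closed at both of its ring C–C bonds (C4–C5 and C2–C3) by cycloaddition/cycloreversion, and the temporary 2,5-dihydro-1,2-oxasilole ring closes in the fused intramolecular mode through the three-atom C1'–O–Si tether. The bridgehead centres of 23 vanish on aromatisation; the only lasting new centre, C5, arises on protonation of 24 and is not controlled here (it is set in step 14). The step needs the methyl-bearing alkyne carbon to bond to the amino-bearing oxazole carbon, which the short tether enforces because only the silicon-bearing carbon can reach oxazole C2; it also needs the alkyne to win over the C4'=C5' alkene (likewise three atoms away) and the furans, which should follow from the gem-diisopropyl effect at silicon and from the fact that only the alkyne adduct is drained irreversibly by nitrile loss.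

Step 14
Reactants: 25 silicon-tethered butenolide (C5 epimers)
Product: 26 silicon-tethered butenolide, (5S,1'S) erythro isomer
Conditions: DBU (0.1 equiv), CH2Cl2, 0 °C → rt
Reagents that add atoms: none
Why: Reversible deprotonation at the acidic γ-position C5 (2-oxidofuran) equilibrates the ring-fusion centre and brings any deconjugated isomer into conjugation (thermodynamic epimerisation); the isomer with the C1' side chain trans to O1 across the oxasilole ring (erythro) should predominate, and the in-ring C1'–O bond lies in the plane of the dienolate so that E1cB loss of the siloxy group should not compete.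

Step 15
Reactants: 26 silicon-tethered butenolide, erythro isomer
Product: 27 (5R)-5-[(1S,2S,4E,6E)-9-[5-(furan-3-ylmethyl)furan-3-yl]-1-hydroxy-2,6-dimethylnona-4,6-dien-1-yl]-3-methylfuran-2(5H)-one
Conditions: Bu4NF, AcOH (1:1), THF, 0 °C → rt
Reagents that add atoms: none
Why: Fluoride opens the strained five-membered alkenylsiloxane at Si–O and then cleaves the C4–Si bond through a pentacoordinate fluorosilicate with protonation at C4 (protodesilylation of a cyclic alkenylsiloxane); the acetic acid buffer should keep the medium too weakly basic to deprotonate C5, so the erythro relationship is kept.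

Step 16
Reactants: 27 erythro hydroxy butenolide
Product: 29 (5E)-5-[(2S,4E,6E)-9-[5-(furan-3-ylmethyl)furan-3-yl]-2,6-dimethylnona-4,6-dien-1-ylidene]-3-methylfuran-2(5H)-one, via alkoxyphosphonium salt 28 (not isolated)
Conditions: PPh3, DIAD, THF, −20 °C → rt
Reagents that add atoms: none
Why: Mitsunobu-type dehydration of a γ-(α-hydroxyalkyl)butenolide: the hydrazide anion removes the acidic C5–H anti-periplanar to the oxyphosphonium group of 28 in an E2 step, and in the erythro isomer this conformer holds C2' on the side of C4, which should give the (5E)-alkene; C2' is not touched.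

**Compound list**

1 | 3-bromofuran | Brc1ccoc1 | starting material
2 | 4-bromofuran-2-carbaldehyde | O=Cc1cc(Br)co1 | starting material
3 | furan-3-yllithium | [Li]c1ccoc1 | intermediate
4 | (4-bromofuran-2-yl)(furan-3-yl)methanol (racemic) | OC(c1ccoc1)c1cc(Br)co1 | intermediate
5 | 4-bromo-2-(furan-3-ylmethyl)furan | Brc1coc(Cc2ccoc2)c1 | intermediate
6 | (3-ethoxy-3-oxopropyl)zinc bromide | CCOC(=O)CC[Zn]Br | starting material
7 | ethyl 3-[5-(furan-3-ylmethyl)furan-3-yl]propanoate | CCOC(=O)CCc1coc(Cc2ccoc2)c1 | intermediate
8 | 3-[5-(furan-3-ylmethyl)furan-3-yl]propanal | O=CCCc1coc(Cc2ccoc2)c1 | intermediate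
9 | 2-(triphenyl-λ5-phosphanylidene)propanal | CC(C=O)=P(c1ccccc1)(c1ccccc1)c1ccccc1 | starting material
10 | (2E)-5-[5-(furan-3-ylmethyl)furan-3-yl]-2-methylpent-2-enal | O=C/C(C)=C/CCc1coc(Cc2ccoc2)c1 | intermediate
11 | 2-(furan-3-ylmethyl)-4-[(3E,5E)-6-iodo-4-methylhexa-3,5-dien-1-yl]furan | I/C=C/C(C)=C/CCc1coc(Cc2ccoc2)c1 | intermediate
12 | [(2R)-3-methoxy-2-methyl-3-oxopropyl]zinc bromide (skeleton of methyl (S)-3-hydroxy-2-methylpropanoate) | COC(=O)[C@@H](C)C[Zn]Br | starting material
13 | methyl (2S,4E,6E)-9-[5-(furan-3-ylmethyl)furan-3-yl]-2,6-dimethylnona-4,6-dienoate | COC(=O)[C@@H](C)C/C=C/C(C)=C/CCc1coc(Cc2ccoc2)c1 | intermediate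
14 | (2S,4E,6E)-9-[5-(furan-3-ylmethyl)furan-3-yl]-2,6-dimethylnona-4,6-dienal | O=C[C@@H](C)C/C=C/C(C)=C/CCc1coc(Cc2ccoc2)c1 | intermediate
15 | ethyl 2-isocyanopropanoate (racemic) | CCOC(=O)C(C)[N+]#[C-] | starting material
16 | morpholine | C1COCCN1 | starting material
17 | 2-isocyano-1-(morpholin-4-yl)propan-1-one (racemic) | CC([N+]#[C-])C(=O)N1CCOCC1 | intermediate
18 | (1S,2S,4E,6E)-9-[5-(furan-3-ylmethyl)furan-3-yl]-2,6-dimethyl-1-[4-methyl-5-(morpholin-4-yl)-1,3-oxazol-2-yl]nona-4,6-dien-1-ol (formed with its 1-epimer) | Cc1nc([C@@H](O)[C@@H](C)C/C=C/C(C)=C/CCc2coc(Cc3ccoc3)c2)oc1N1CCOCC1 | intermediate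
19 | dichlorodi(propan-2-yl)silane | CC(C)[Si](Cl)(Cl)C(C)C | starting material
20 | prop-1-yn-1-ylmagnesium bromide | CC#C[Mg]Br | starting material
21 | chlorodi(propan-2-yl)(prop-1-yn-1-yl)silane | CC#C[Si](Cl)(C(C)C)C(C)C | intermediate
22 | 4-{2-[(1S,2S,4E,6E)-1-{[di(propan-2-yl)(prop-1-yn-1-yl)silyl]oxy}-9-[5-(furan-3-ylmethyl)furan-3-yl]-2,6-dimethylnona-4,6-dien-1-yl]-4-methyl-1,3-oxazol-5-yl}morpholine | Cc1nc([C@@H](O[Si](C#CC)(C(C)C)C(C)C)[C@@H](C)C/C=C/C(C)=C/CCc2coc(Cc3ccoc3)c2)oc1N1CCOCC1 | intermediate
23 | oxa-bridged cycloadduct: 7-oxa-2-azabicyclo[2.2.1]hepta-2,5-diene from addition of the alkyne across oxazole C2/C5, with the Si(i-Pr)2–O–C1'H bridge closing a 2,5-dihydro-1,2-oxasilole (bridgeheads unassigned) | CC1=C2[Si](C(C)C)(C(C)C)O[C@@H]([C@@H](C)C/C=C/C(C)=C/CCc4coc(Cc5ccoc5)c4)C23OC1(N6CCOCC6)C(C)=N3 | intermediate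
24 | aminofuran: 3-methyl-2-(morpholin-4-yl)furan whose C4 and C5 carry the Si(i-Pr)2–O–C1'H(side chain) bridge | Cc1c(N2CCOCC2)oc2c1[Si](C(C)C)(C(C)C)O[C@H]2[C@@H](C)C/C=C/C(C)=C/CCc3coc(Cc4ccoc4)c3 | intermediate
25 | silicon-tethered butenolide: 3-methylfuran-2(5H)-one with C5 bonded to C1' of the (1'S,2'S,4'E,6'E) side chain and Si(i-Pr)2 joining C4 to the oxygen on C1'; both C5 epimers | CC1=C2C(OC1=O)[C@H]([C@@H](C)C/C=C/C(C)=C/CCc3coc(Cc4ccoc4)c3)O[Si]2(C(C)C)C(C)C | intermediate
26 | silicon-tethered butenolide, (5S,1'S,2'S) erythro isomer (side chain trans to O1 across the oxasilole) | CC1=C2[C@@H](OC1=O)[C@H]([C@@H](C)C/C=C/C(C)=C/CCc3coc(Cc4ccoc4)c3)O[Si]2(C(C)C)C(C)C | intermediate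
27 | (5R)-5-[(1S,2S,4E,6E)-9-[5-(furan-3-ylmethyl)furan-3-yl]-1-hydroxy-2,6-dimethylnona-4,6-dien-1-yl]-3-methylfuran-2(5H)-one (erythro) | CC1=C[C@@H](OC1=O)[C@@H](O)[C@@H](C)C/C=C/C(C)=C/CCc2coc(Cc3ccoc3)c2 | intermediate
28 | alkoxyphosphonium salt: C1'-O-triphenylphosphonium derivative of 27 (cation shown) | CC1=C[C@@H](OC1=O)[C@@H](O[P+](c2ccccc2)(c2ccccc2)c2ccccc2)[C@@H](C)C/C=C/C(C)=C/CCc2coc(Cc3ccoc3)c2 | intermediate
29 | (5E)-5-[(2S,4E,6E)-9-[5-(furan-3-ylmethyl)furan-3-yl]-2,6-dimethylnona-4,6-dien-1-ylidene]-3-methylfuran-2(5H)-one | CC1=C/C(=C\[C@@H](C)C/C=C/C(C)=C/CCc2coc(Cc3ccoc3)c2)OC1=O | target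

**Step count and risks**

Total: 16 steps. Longest linear sequence: 14 steps (steps 1–8, 10, 12–16); steps 9 and 11 prepare isocyanide 17 and chlorosilane 21.

Steps most likely to fail:

Step 13. The unactivated alkynylsilane may add too slowly, so that the oxazole is consumed by cycloaddition to the C4'=C5' alkene or by thermal ring-opening, or the Si–O tether may be hydrolysed before cyclisation.

Step 14. The thermodynamic preference for the erythro epimer may be too small, or the base may trigger ring-opening elimination of the siloxy group and lead into the 5Z series.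

Step 16. The concerted anti-elimination may leak into an E1cB pathway, or the phosphine may isomerise the more strained (5E)-alkene; both would erode the geometry toward 5Z. The fallback sets out from 27 and returns at 29. Compound 27 is taken through the mesylate F1 (MsCl, Et3N, CH2Cl2, 0 °C, then DBU) under equilibrating conditions to the (5Z)-isomer F2. F2 is photoisomerised by direct irradiation above 300 nm, where only the alkylidenebutenolide chromophore absorbs, to an E/Z mixture from which 29 is separated and F2 is recycled.

**Further compounds**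

F1 | step 16 | mesylate of 27 | CC1=C[C@@H](OC1=O)[C@@H](OS(C)(=O)=O)[C@@H](C)C/C=C/C(C)=C/CCc2coc(Cc3ccoc3)c2
F2 | step 16 | (5Z)-isomer of 29 | CC1=C/C(=C/[C@@H](C)C/C=C/C(C)=C/CCc2coc(Cc3ccoc3)c2)OC1=O
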